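**Plan**

- Cyclohexene numbering: C1 (CH bearing ring A), C2=C3(CH3), C4, C5, C6 (quaternary: CH3 and styryl arm). The retrosynthesis cuts, in this order, the lactone of coumarin A (back to a ring A phenol), the styryl C=C between the C6 arm and C8 of coumarin B, the ring bond C1–C2, and the C1–aryl bond.
- Enabling feature: C1 is a benzylic CH on the electron-rich ring A, flanked by the alkene carbon C2 of the C2=C3(CH3) unit and by the quaternary C6. C1–C2 can therefore be closed from a benzylic radical (from a chloride) and an alkenylnickel (from a (Z)-alkenyl iodide) held in one chain.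
- Forward: a (Z)-iodoalkene chain is built from propargyl alcohol, extended to a geraniol-type dienol, epoxidised and rearranged to an α-quaternary aldehyde. Ring A is added as a Grignard reagent, the benzylic chloride is closed to the cyclohexene (first ring), coumarin B is attached by Horner–Wadsworth–Emmons olefination, and coumarin A is annulated last.
- Stereochemistry: C6 comes from a Sharpless epoxidation whose tertiary centre is transferred with inversion in an epoxy silyl ether rearrangement. C1 is set in the ring closure by a chiral nickel bis(oxazoline) catalyst acting on a planar benzylic radical (aryl cis to the CH2O arm). The (Z)-iodide fixes the ring alkene, and the olefination gives the (E)-styryl bond.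

Key step: step 12

Assumption: the ligand antipode that gives (1R) in step 12 cannot be predicted for this ring-closing variant, so both antipodes of the bis(oxazoline) are taken as available and the one matched to C6 is used.

**Route**

Step 1
Reactants: 1 prop-2-yn-1-ol
Product: 3 (Z)-3-iodo-2-methylprop-2-en-1-ol, via alkenylmagnesium alkoxide 2 (not isolated)
Conditions: MeMgBr (3 equiv), CuI (10 mol%), THF, −10 °C to rt; then I2, THF, −10 °C
Reagents that add atoms: methylmagnesium bromide C[Mg]Br; iodine II
Why: Copper-catalysed carbomagnesiation of propargyl alcohol proceeds by anti addition through the chelated alkenylmagnesium alkoxide 2, so iodinolysis with retention should place iodine cis to the CH2OH carbon, the geometry the later ring closure requires.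

Step 2
Reactants: 3 (Z)-3-iodo-2-methylprop-2-en-1-ol
Product: 4 (Z)-3-bromo-1-iodo-2-methylprop-1-ene
Conditions: CBr4, PPh3, CH2Cl2, 0 °C
Reagents that add atoms: carbon tetrabromide BrC(Br)(Br)Br
Why: Appel bromination of the primary allylic alcohol under neutral conditions should leave the alkenyl iodide and its geometry untouched.

Step 3
Reactants: 5 trimethyl(prop-1-yn-1-yl)silane; 4 (Z)-3-bromo-1-iodo-2-methylprop-1-ene
Product: 7 [(5Z)-6-iodo-5-methylhex-5-en-1-yn-1-yl]trimethylsilane, via silylpropargyllithium 6 (not isolated)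
Conditions: n-BuLi, THF, −78 °C; then 4, −78 °C to 0 °C
Reagents that add atoms: none
Why: The propargylic lithium reagent from 1-(trimethylsilyl)propyne alkylates primary allylic bromides at its propargylic carbon (SN2), the silyl group suppressing allenyl products, and it is too stabilised to exchange with the alkenyl iodide.

Step 4
Reactants: 7 [(5Z)-6-iodo-5-methylhex-5-en-1-yn-1-yl]trimethylsilane
Product: 8 (1Z)-1-iodo-2-methylhex-1-en-5-yne
Conditions: K2CO3, MeOH, rt
Reagents that add atoms: none
Why: Base-mediated methanolysis of the alkynyl C–Si bond is a standard protodesilylation that should not affect the alkenyl iodide.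

Step 5
Reactants: 8 (1Z)-1-iodo-2-methylhex-1-en-5-yne
Product: 10 (2E,6Z)-7-iodo-3,6-dimethylhepta-2,6-dien-1-ol, via alkenyldimethylalane 9 (not isolated)
Conditions: AlMe3 (2.5 equiv), Cp2ZrCl2 (25 mol%), CH2Cl2, 0 °C to rt; then (CH2O)n, THF, 0 °C to rt; aqueous NH4Cl
Reagents that add atoms: trimethylaluminium C[Al](C)C; formaldehyde (from paraformaldehyde) C=O
Why: Zirconium-catalysed carboalumination (Negishi) adds methyl and aluminium syn and regioselectively to the terminal alkyne, and trapping of alkenylalane 9 with formaldehyde with retention should give the (E)-allylic alcohol, alkenyl iodides being inert to AlMe3.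

Step 6
Reactants: 10 (2E,6Z)-7-iodo-3,6-dimethylhepta-2,6-dien-1-ol
Product: 11 [(2R,3R)-3-[(3Z)-4-iodo-3-methylbut-3-en-1-yl]-3-methyloxiran-2-yl]methanol
Conditions: Ti(OiPr)4 (10 mol%), D-(−)-diethyl tartrate (12 mol%), t-BuOOH, 4 Å molecular sieves, CH2Cl2, −20 °C
Reagents that add atoms: tert-butyl hydroperoxide CC(C)(C)OO
Why: Sharpless asymmetric epoxidation with the D-(−)-tartrate should deliver oxygen to the face of this geraniol-type (E)-allylic alcohol that gives the (2R,3R)-epoxide (the mirror image of the L-(+)-tartrate outcome with geraniol), setting both epoxide centres under reagent control and leaving the non-allylic iodoalkene untouched.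

Step 7
Reactants: 11 [(2R,3R)-3-[(3Z)-4-iodo-3-methylbut-3-en-1-yl]-3-methyloxiran-2-yl]methanol
Product: 12 tert-butyl{[(2R,3R)-3-[(3Z)-4-iodo-3-methylbut-3-en-1-yl]-3-methyloxiran-2-yl]methoxy}dimethylsilane
Conditions: TBSCl, imidazole, DMF, 0 °C to rt
Reagents that add atoms: tert-butyldimethylsilyl chloride CC(C)(C)[Si](C)(C)Cl
Why: Standard silylation of a primary alcohol, giving the siloxymethyl group that migrates in step 8 and protects the arm until step 13.

Step 8
Reactants: 12 tert-butyl{[(2R,3R)-3-[(3Z)-4-iodo-3-methylbut-3-en-1-yl]-3-methyloxiran-2-yl]methoxy}dimethylsilane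
Product: 13 (2R,5Z)-2-{[tert-butyl(dimethyl)silyl]oxymethyl}-6-iodo-2,5-dimethylhex-5-enal
Conditions: MeAl(OAr)2 (2 equiv; Ar = 4-bromo-2,6-di-tert-butylphenyl, made from AlMe3 and 2 ArOH), CH2Cl2, −78 °C
Reagents that add atoms: none
Why: In this organoaluminium-promoted epoxy silyl ether rearrangement (semipinacol type) the bulky oxophilic Lewis acid opens the epoxide at the tertiary carbon and the siloxymethyl group shifts to it anti to the departing oxygen, so that carbon is inverted stereospecifically and becomes the (R)-quaternary centre bearing CHO, CH3 and CH2OTBS (the future C6).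

Step 9
Reactants: 14 4-bromo-3-methoxyphenol
Product: 15 1-bromo-2-methoxy-4-(methoxymethoxy)benzene
Conditions: MOMCl, iPr2NEt, CH2Cl2, 0 °C to rt
Reagents that add atoms: chloromethyl methyl ether COCCl
Why: O-Alkylation of the only free phenol gives a MOM ether that survives Grignard formation, chlorination, the cathodic step and fluoride.

Step 10
Reactants: 15 1-bromo-2-methoxy-4-(methoxymethoxy)benzene; 13 (2R,5Z)-2-{[tert-butyl(dimethyl)silyl]oxymethyl}-6-iodo-2,5-dimethylhex-5-enal
Product: 17 (2R,5Z)-2-{[tert-butyl(dimethyl)silyl]oxymethyl}-6-iodo-1-[2-methoxy-4-(methoxymethoxy)phenyl]-2,5-dimethylhex-5-en-1-ol (both C1 epimers), via arylmagnesium bromide 16 (not isolated)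
Conditions: Mg turnings, THF, reflux; then 13, THF, −20 °C to 0 °C; aqueous NH4Cl
Reagents that add atoms: none
Why: Grignard addition to a non-enolisable α-quaternary aldehyde should be clean, arylmagnesium halides do not attack alkenyl iodides without a catalyst, and the carbinol configuration is left uncontrolled because C1 is later set from a radical.

Step 11
Reactants: 17 (2R,5Z)-2-{[tert-butyl(dimethyl)silyl]oxymethyl}-6-iodo-1-[2-methoxy-4-(methoxymethoxy)phenyl]-2,5-dimethylhex-5-en-1-ol
Product: 18 tert-butyl({(2R,5Z)-2-{chloro[2-methoxy-4-(methoxymethoxy)phenyl]methyl}-6-iodo-2,5-dimethylhex-5-en-1-yl}oxy)dimethylsilane (both epimers at the CHCl carbon)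
Conditions: 1-chloro-N,N,2-trimethylprop-1-en-1-amine, CH2Cl2, 0 °C; evaporated and used crude under anhydrous conditions
Reagents that add atoms: 1-chloro-N,N,2-trimethylprop-1-en-1-amine CC(C)=C(Cl)N(C)C
Why: The α-chloroenamine turns alcohols into chlorides under neutral conditions (deoxychlorination releasing only an amide, so MOM and TBS survive), and the 2,4-dialkoxybenzylic position ionises easily enough to substitute despite the neighbouring quaternary carbon, which also excludes elimination.

Step 12
Reactants: 18 tert-butyl({(2R,5Z)-2-{chloro[2-methoxy-4-(methoxymethoxy)phenyl]methyl}-6-iodo-2,5-dimethylhex-5-en-1-yl}oxy)dimethylsilane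
Product: 19 tert-butyl({(1S,2R)-2-[2-methoxy-4-(methoxymethoxy)phenyl]-1,4-dimethylcyclohex-3-en-1-yl}methoxy)dimethylsilane (route numbering: C1 R, aryl cis to the CH2OTBS arm on C6)
Conditions: NiBr2(dme) (10 mol%), chiral 2,2'-(cyclopropane-1,1-diyl)bis(indano-oxazoline) ligand (12 mol%, matched antipode), NaI, DMA, carbon-foam cathode, zinc anode, undivided cell, constant current, high dilution, 0 °C
Reagents that add atoms: none
Why: Proposed new method: NiBr2(dme)/bis(oxazoline) is reduced at the cathode to low-valent nickel, which inserts into the alkenyl C–I bond of 18, while a monovalent nickel species abstracts the benzylic chlorine to give a planar 2,4-dialkoxybenzylic radical; capture of this radical at the alkenylnickel centre and reductive elimination from the resulting seven-membered trivalent nickelacycle form C1–C2. The closest known reaction type is the nickel/bis(oxazoline)-catalysed enantioconvergent reductive coupling of alkenyl halides with secondary benzylic chlorides, run with a metal reductant or electrochemically, which is established between two molecules but not as a ring closure onto a benzylic carbon next to a quaternary centre. The six-membered ring closes by joining the chain termini C1 and C2 in a C(sp3)–C(sp2) reductive elimination (in radical terms a 6-endo closure, and a direct 6-endo radical addition with loss of iodine would converge on the same cyclohexene), so the C2=C3 double bond stays inside the ring. The new stereocentre C1 is set under catalyst control, since both chloride epimers give the same radical and the two C6 substituents (CH3 and CH2OTBS) are too similar to bias it strongly; the ligand antipode that places the aryl group cis to CH2OTBS (1R) is used, and chromatographic removal of the minor C1 epimer should also raise the enantiomeric purity inherited from step 6. The step needs cyclisation to outrun protodehalogenation and dimerisation, which the short tether, high dilution and the (Z)-geometry of the iodide (iodine cis to the chain) should secure, and the MOM and TBS ethers are inert to the reducing medium.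

Step 13
Reactants: 19 tert-butyl({(1S,2R)-2-[2-methoxy-4-(methoxymethoxy)phenyl]-1,4-dimethylcyclohex-3-en-1-yl}methoxy)dimethylsilane
Product: 20 {(1S,2R)-2-[2-methoxy-4-(methoxymethoxy)phenyl]-1,4-dimethylcyclohex-3-en-1-yl}methanol
Conditions: Bu4NF, THF, rt
Reagents that add atoms: none
Why: Fluoride-mediated desilylation of the neopentyl TBS ether, to which the aryl MOM ether and the alkene are inert.

Step 14
Reactants: 20 {(1S,2R)-2-[2-methoxy-4-(methoxymethoxy)phenyl]-1,4-dimethylcyclohex-3-en-1-yl}methanol
Product: 21 (1S,2S)-2-[2-methoxy-4-(methoxymethoxy)phenyl]-1,4-dimethylcyclohex-3-ene-1-carbaldehyde (same spatial arrangement as 20; the descriptor at the aryl-bearing carbon changes by priority only)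
Conditions: Dess–Martin periodinane, CH2Cl2, 0 °C to rt
Reagents that add atoms: none
Why: Dess–Martin oxidation of the neopentyl primary alcohol gives a non-enolisable aldehyde, so neither C6 nor the doubly activated C1–H is at risk.

Step 15
Reactants: 22 2-methylbenzene-1,3-diol (2-methylresorcinol)
Product: 23 7-hydroxy-8-methyl-2H-chromen-2-one
Conditions: malic acid, concentrated H2SO4, 110 °C
Reagents that add atoms: malic acid OC(CC(=O)O)C(=O)O
Why: Pechmann condensation, in which malic acid loses CO and water to formylacetic acid that attacks the resorcinol at the position ortho to one OH and para to the other (both free positions are equivalent) and lactonises.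

Step 16
Reactants: 23 7-hydroxy-8-methyl-2H-chromen-2-one
Product: 24 7-methoxy-8-methyl-2H-chromen-2-one
Conditions: MeI, K2CO3, acetone, reflux
Reagents that add atoms: iodomethane CI
Why: Williamson O-methylation of the phenol under mild carbonate conditions that the lactone tolerates.

Step 17
Reactants: 24 7-methoxy-8-methyl-2H-chromen-2-one
Product: 25 8-(bromomethyl)-7-methoxy-2H-chromen-2-one
Conditions: NBS, AIBN (catalytic), PhCF3, reflux
Reagents that add atoms: N-bromosuccinimide O=C1CCC(=O)N1Br
Why: Wohl–Ziegler radical bromination should take the benzylic C8 methyl group in preference to the electron-poor pyranone ring.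

Step 18
Reactants: 25 8-(bromomethyl)-7-methoxy-2H-chromen-2-one
Product: 26 diethyl [(7-methoxy-2-oxo-2H-chromen-8-yl)methyl]phosphonate
Conditions: P(OEt)3, neat, 130 °C
Reagents that add atoms: triethyl phosphite CCOP(OCC)OCC
Why: Michaelis–Arbuzov reaction of a reactive benzylic bromide with triethyl phosphite.

Step 19
Reactants: 26 diethyl [(7-methoxy-2-oxo-2H-chromen-8-yl)methyl]phosphonate; 21 (1S,2S)-2-[2-methoxy-4-(methoxymethoxy)phenyl]-1,4-dimethylcyclohex-3-ene-1-carbaldehyde
Product: 28 7-methoxy-8-[(E)-2-{(1R,2R)-2-[2-methoxy-4-(methoxymethoxy)phenyl]-1,4-dimethylcyclohex-3-en-1-yl}ethenyl]-2H-chromen-2-one, via sodium phosphonate carbanion 27 (not isolated)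
Conditions: NaN(SiMe3)2, THF, −78 °C; then 21, −78 °C to rt
Reagents that add atoms: none
Why: Horner–Wadsworth–Emmons olefination with a benzylic phosphonate anion gives the (E)-alkene, the quaternary substituent on the aldehyde reinforcing that preference, while the non-nucleophilic amide base spares the lactone and the aldehyde cannot epimerise.

Step 20
Reactants: 28 7-methoxy-8-[(E)-2-{(1R,2R)-2-[2-methoxy-4-(methoxymethoxy)phenyl]-1,4-dimethylcyclohex-3-en-1-yl}ethenyl]-2H-chromen-2-one
Product: 29 8-[(E)-2-{(1R,2R)-2-(4-hydroxy-2-methoxyphenyl)-1,4-dimethylcyclohex-3-en-1-yl}ethenyl]-7-methoxy-2H-chromen-2-one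
Conditions: 2 M HCl, MeOH/THF, 45 °C
Reagents that add atoms: none
Why: Acid-catalysed acetal exchange removes the aryl MOM ether under conditions too mild to protonate the trisubstituted alkene or open the coumarin.

Step 21
Reactants: 29 8-[(E)-2-{(1R,2R)-2-(4-hydroxy-2-methoxyphenyl)-1,4-dimethylcyclohex-3-en-1-yl}ethenyl]-7-methoxy-2H-chromen-2-one
Product: 30 2-hydroxy-4-methoxy-5-{(1R,6R)-6-[(E)-2-(7-methoxy-2-oxo-2H-chromen-8-yl)ethenyl]-3,6-dimethylcyclohex-2-en-1-yl}benzaldehyde
Conditions: MgCl2, Et3N, (CH2O)n, MeCN, reflux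
Reagents that add atoms: formaldehyde (from paraformaldehyde) C=O
Why: Magnesium-mediated ortho-formylation (Casnati–Skattebøl) acts only ortho to the phenoxide, and of the two ortho positions the one para to OMe is open whereas the one between the two oxygens is shielded by the methoxy group.

Step 22
Reactants: 30 2-hydroxy-4-methoxy-5-{(1R,6R)-6-[(E)-2-(7-methoxy-2-oxo-2H-chromen-8-yl)ethenyl]-3,6-dimethylcyclohex-2-en-1-yl}benzaldehyde
Product: 32 7-methoxy-6-{(1R,6R)-6-[(E)-2-(7-methoxy-2-oxo-2H-chromen-8-yl)ethenyl]-3,6-dimethylcyclohex-2-en-1-yl}-2H-chromen-2-one (CNP0287121.3), via ethyl (E)-hydroxycinnamate 31 (not isolated)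
Conditions: Ph3P=CHCO2Et, N,N-diethylaniline, reflux
Reagents that add atoms: ethyl (triphenylphosphoranylidene)acetate CCOC(=O)C=P(c1ccccc1)(c1ccccc1)c1ccccc1
Why: Wittig olefination of the salicylaldehyde gives cinnamate 31, which at the temperature of refluxing N,N-diethylaniline isomerises and lactonises onto the ortho hydroxyl, a standard route to 7-oxygenated coumarins that touches neither stereocentre.

**Compound list**

1 | prop-2-yn-1-ol | C#CCO | starting material
2 | bromomagnesium (Z)-3-(bromomagnesio)-2-methylprop-2-en-1-olate | Br[Mg]/C=C(C)\CO[Mg]Br | intermediate (not isolated)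
3 | (Z)-3-iodo-2-methylprop-2-en-1-ol | OC/C(C)=C\I | intermediate
4 | (Z)-3-bromo-1-iodo-2-methylprop-1-ene | BrC/C(C)=C\I | intermediate
5 | trimethyl(prop-1-yn-1-yl)silane | CC#C[Si](C)(C)C | starting material
6 | [3-(trimethylsilyl)prop-2-yn-1-yl]lithium | [Li]CC#C[Si](C)(C)C | intermediate (not isolated)
7 | [(5Z)-6-iodo-5-methylhex-5-en-1-yn-1-yl]trimethylsilane | C[Si](C)(C)C#CCC/C(C)=C\I | intermediate
8 | (1Z)-1-iodo-2-methylhex-1-en-5-yne | C#CCC/C(C)=C\I | intermediate
9 | [(1E,5Z)-6-iodo-2,5-dimethylhexa-1,5-dien-1-yl]dimethylalane | C[Al](C)/C=C(\C)CC/C(C)=C\I | intermediate (not isolated)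
10 | (2E,6Z)-7-iodo-3,6-dimethylhepta-2,6-dien-1-ol | OC/C=C(\C)CC/C(C)=C\I | intermediate
11 | [(2R,3R)-3-[(3Z)-4-iodo-3-methylbut-3-en-1-yl]-3-methyloxiran-2-yl]methanol | OC[C@H]1O[C@]1(C)CC/C(C)=C\I | intermediate
12 | tert-butyl{[(2R,3R)-3-[(3Z)-4-iodo-3-methylbut-3-en-1-yl]-3-methyloxiran-2-yl]methoxy}dimethylsilane | CC(C)(C)[Si](C)(C)OC[C@H]1O[C@]1(C)CC/C(C)=C\I | intermediate
13 | (2R,5Z)-2-{[tert-butyl(dimethyl)silyl]oxymethyl}-6-iodo-2,5-dimethylhex-5-enal | O=C[C@@](C)(CO[Si](C)(C)C(C)(C)C)CC/C(C)=C\I | intermediate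
14 | 4-bromo-3-methoxyphenol | COc1cc(O)ccc1Br | starting material
15 | 1-bromo-2-methoxy-4-(methoxymethoxy)benzene | COCOc1ccc(Br)c(OC)c1 | intermediate
16 | [2-methoxy-4-(methoxymethoxy)phenyl]magnesium bromide | COCOc1ccc([Mg]Br)c(OC)c1 | intermediate (not isolated)
17 | (2R,5Z)-2-{[tert-butyl(dimethyl)silyl]oxymethyl}-6-iodo-1-[2-methoxy-4-(methoxymethoxy)phenyl]-2,5-dimethylhex-5-en-1-ol, both C1 epimers | COCOc1ccc(C(O)[C@@](C)(CO[Si](C)(C)C(C)(C)C)CC/C(C)=C\I)c(OC)c1 | intermediate
18 | tert-butyl({(2R,5Z)-2-{chloro[2-methoxy-4-(methoxymethoxy)phenyl]methyl}-6-iodo-2,5-dimethylhex-5-en-1-yl}oxy)dimethylsilane, both CHCl epimers | COCOc1ccc(C(Cl)[C@@](C)(CO[Si](C)(C)C(C)(C)C)CC/C(C)=C\I)c(OC)c1 | intermediate (key-step precursor)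
19 | tert-butyl({(1S,2R)-2-[2-methoxy-4-(methoxymethoxy)phenyl]-1,4-dimethylcyclohex-3-en-1-yl}methoxy)dimethylsilane | COCOc1ccc([C@@H]2C=C(C)CC[C@]2(C)CO[Si](C)(C)C(C)(C)C)c(OC)c1 | intermediate (key-step product)
20 | {(1S,2R)-2-[2-methoxy-4-(methoxymethoxy)phenyl]-1,4-dimethylcyclohex-3-en-1-yl}methanol | COCOc1ccc([C@@H]2C=C(C)CC[C@]2(C)CO)c(OC)c1 | intermediate
21 | (1S,2S)-2-[2-methoxy-4-(methoxymethoxy)phenyl]-1,4-dimethylcyclohex-3-ene-1-carbaldehyde | COCOc1ccc([C@@H]2C=C(C)CC[C@]2(C)C=O)c(OC)c1 | intermediate
22 | 2-methylbenzene-1,3-diol | Cc1c(O)cccc1O | starting material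
23 | 7-hydroxy-8-methyl-2H-chromen-2-one | Cc1c(O)ccc2ccc(=O)oc12 | intermediate
24 | 7-methoxy-8-methyl-2H-chromen-2-one | COc1ccc2ccc(=O)oc2c1C | intermediate
25 | 8-(bromomethyl)-7-methoxy-2H-chromen-2-one | COc1ccc2ccc(=O)oc2c1CBr | intermediate
26 | diethyl [(7-methoxy-2-oxo-2H-chromen-8-yl)methyl]phosphonate | CCOP(=O)(Cc1c(OC)ccc2ccc(=O)oc12)OCC | intermediate
27 | sodium (diethoxyphosphoryl)(7-methoxy-2-oxo-2H-chromen-8-yl)methanide | CCOP(=O)([CH-]c1c(OC)ccc2ccc(=O)oc12)OCC.[Na+] | intermediate (not isolated)
28 | 7-methoxy-8-[(E)-2-{(1R,2R)-2-[2-methoxy-4-(methoxymethoxy)phenyl]-1,4-dimethylcyclohex-3-en-1-yl}ethenyl]-2H-chromen-2-one | COCOc1ccc([C@@H]2C=C(C)CC[C@]2(C)/C=C/c2c(OC)ccc3ccc(=O)oc23)c(OC)c1 | intermediate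
29 | 8-[(E)-2-{(1R,2R)-2-(4-hydroxy-2-methoxyphenyl)-1,4-dimethylcyclohex-3-en-1-yl}ethenyl]-7-methoxy-2H-chromen-2-one | Oc1ccc([C@@H]2C=C(C)CC[C@]2(C)/C=C/c2c(OC)ccc3ccc(=O)oc23)c(OC)c1 | intermediate
30 | 2-hydroxy-4-methoxy-5-{(1R,6R)-6-[(E)-2-(7-methoxy-2-oxo-2H-chromen-8-yl)ethenyl]-3,6-dimethylcyclohex-2-en-1-yl}benzaldehyde | O=Cc1cc([C@@H]2C=C(C)CC[C@]2(C)/C=C/c2c(OC)ccc3ccc(=O)oc23)c(OC)cc1O | intermediate
31 | ethyl (E)-3-(2-hydroxy-4-methoxy-5-{(1R,6R)-6-[(E)-2-(7-methoxy-2-oxo-2H-chromen-8-yl)ethenyl]-3,6-dimethylcyclohex-2-en-1-yl}phenyl)prop-2-enoate | CCOC(=O)/C=C/c1cc([C@@H]2C=C(C)CC[C@]2(C)/C=C/c2c(OC)ccc3ccc(=O)oc23)c(OC)cc1O | intermediate (not isolated)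
32 | 7-methoxy-6-{(1R,6R)-6-[(E)-2-(7-methoxy-2-oxo-2H-chromen-8-yl)ethenyl]-3,6-dimethylcyclohex-2-en-1-yl}-2H-chromen-2-one | COc1cc2oc(=O)ccc2cc1[C@@H]1C=C(C)CC[C@]1(C)/C=C/c1c(OC)ccc2ccc(=O)oc12 | target

**Step count and risks**

Total steps: 22. Longest linear sequence: 17 (steps 1–8, 10–14, 19–22).

Steps most likely to fail:

1. Step 12 (nickel electroreductive ring closure). The process at risk is reduction of the C–I or C–Cl bond without ring closure, intermolecular coupling, ionisation of the electron-rich benzylic chloride before the radical forms, or weak catalyst control over C1. The fallback sets out from chloride 18. LiCl-mediated insertion of zinc dust (THF, 25 °C) into the benzylic C–Cl bond, which is faster than insertion into an alkenyl iodide, would give the secondary benzylic zinc chloride F1. Addition of Pd(OAc)2 and 2-dicyclohexylphosphino-2',6'-dimethoxybiphenyl then closes the same C1–C2 bond by intramolecular Negishi coupling at zerovalent palladium. C1 is then set under substrate control only, so 19 is expected together with its C1 epimer, tert-butyl({(1S,2S)-2-[2-methoxy-4-(methoxymethoxy)phenyl]-1,4-dimethylcyclohex-3-en-1-yl}methoxy)dimethylsilane F2, and chromatographic separation returns the route at 19.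

2. Step 19 (Horner–Wadsworth–Emmons olefination). The process at risk is slow addition of the benzylic phosphonate anion to the hindered α-quaternary aldehyde, with competing attack of the anion on the coumarin lactone or enoate of a second molecule. The fallback sets out from aldehyde 21. Wittig methylenation (Ph3PCH3Br, KN(SiMe3)2, THF) would give the terminal alkene 1-[(1R,6R)-6-ethenyl-3,6-dimethylcyclohex-2-en-1-yl]-2-methoxy-4-(methoxymethoxy)benzene F3, which has no allylic hydrogen on the quaternary side. Its coupling partner is made from 7-hydroxycoumarin by iodination (I2, KI, aqueous NH3) to 7-hydroxy-8-iodo-2H-chromen-2-one F4 and O-methylation (MeI, K2CO3) to 8-iodo-7-methoxy-2H-chromen-2-one F5. A Mizoroki–Heck reaction of F3 with F5 (Pd(OAc)2, Bu4NCl, NaHCO3, DMF, 80 °C) should arylate the terminal carbon and give the (E)-alkene, returning the route at 28.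

3. Step 21 (ortho-formylation). The process at risk is formylation at the wrong ortho position (between the two oxygens) or stalled conversion of the hindered phenoxide. The fallback sets out from phenol 29 and replaces steps 21 and 22. Esterification with propiolic acid (N,N'-dicyclohexylcarbodiimide, CH2Cl2, 0 °C) would give 3-methoxy-4-{(1R,6R)-6-[(E)-2-(7-methoxy-2-oxo-2H-chromen-8-yl)ethenyl]-3,6-dimethylcyclohex-2-en-1-yl}phenyl prop-2-ynoate F6. Gold-catalysed intramolecular hydroarylation ((Ph3P)AuCl/AgOTf, 1,2-dichloroethane, rt to 60 °C) then lets the ring carbon para to OMe attack the activated alkyne in a 6-endo closure, forming coumarin A directly and returning the route at 32.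

**Further compounds**

F1 | step 12 | chloro{(2R,5Z)-2-{[tert-butyl(dimethyl)silyl]oxymethyl}-6-iodo-1-[2-methoxy-4-(methoxymethoxy)phenyl]-2,5-dimethylhex-5-en-1-yl}zinc | COCOc1ccc(C([Zn]Cl)[C@@](C)(CO[Si](C)(C)C(C)(C)C)CC/C(C)=C\I)c(OC)c1
F2 | step 12 | tert-butyl({(1S,2S)-2-[2-methoxy-4-(methoxymethoxy)phenyl]-1,4-dimethylcyclohex-3-en-1-yl}methoxy)dimethylsilane | COCOc1ccc([C@H]2C=C(C)CC[C@]2(C)CO[Si](C)(C)C(C)(C)C)c(OC)c1
F3 | step 19 | 1-[(1R,6R)-6-ethenyl-3,6-dimethylcyclohex-2-en-1-yl]-2-methoxy-4-(methoxymethoxy)benzene | COCOc1ccc([C@@H]2C=C(C)CC[C@]2(C)C=C)c(OC)c1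
F4 | step 19 | 7-hydroxy-8-iodo-2H-chromen-2-one | Oc1ccc2ccc(=O)oc2c1I
F5 | step 19 | 8-iodo-7-methoxy-2H-chromen-2-one | COc1ccc2ccc(=O)oc2c1I
F6 | step 21 | 3-methoxy-4-{(1R,6R)-6-[(E)-2-(7-methoxy-2-oxo-2H-chromen-8-yl)ethenyl]-3,6-dimethylcyclohex-2-en-1-yl}phenyl prop-2-ynoate | C#CC(=O)Oc1ccc([C@@H]2C=C(C)CC[C@]2(C)/C=C/c2c(OC)ccc3ccc(=O)oc23)c(OC)c1
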